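The readings were generated by integration with made-up constants; noise was put on by code.

E and L together cannot be the whole fate of Q in the ochre flask, because at 60.0 min they hold 14.5% of the Q charged while E is already nearly gone, so most of the Q must have left through E into something unread.

| setting | ochre | green | flask |
|---|---|---|---|
| Q | 0.013 M | 0.026 M | 0.013 M |
| X | 0.0195 M | 0.0195 M | 0.0195 M |
| remark | the very flask that is asked about, followed so far | run made earlier |  |
| time |  |  | 2.0 h |

- ochre (time / min: E / %, L / %): 2.00: 8.9, 0.4; 6.00: 14.9, 1.4; 20.0: 8.8, 8.2; 60.0: 1.0, 13.5
- green (time / min: E / %, L / %): 2.00: 8.9, 0.9; 6.00: 13.3, 1.6; 15.0: 8.8, 6.4; 50.0: 2.4, 10.7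

(scatter of a reading: 0.5 percentage points)

- the earlier runs were read with a standard deviation of 0.5 percentage points

- when, up to 2.0 h, the flask holds most E
- the amount of E, in percent of the Q charged, at that time

In the ochre flask Q is the smaller charge and, taking one X for each Q, the limiting reagent, so its balance reads: Q charged equals Q left, plus E, plus what E has become. If Q passes through E and E is lost in first order, the area under the E curve equals the mean stay of E, 4.18 min, read from the ochre readings with Q taken as spent by the last one. A second way takes the rise between the first two readings under a steady supply and gives 2.59 min, which is less. This second way cheats, since at least 16.3% of the Q has reacted by 6.00 min, so the supply is not steady and E levels off early. The area is the figure to trust. It is shorter than the 18.4 min e-folding time of the late ochre readings, so E follows its fading supply, and its top stands where supply equals E divided by the stay, near the reading of 14.9%.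

The forecast gives 15.3% (from 14.3% to 17%) at 0.11 h (from 0.07 h to 0.15 h), adding that “sparse sampling leaves it uncertain”.

The flask gives 15.4% at 0.124 h.

    E → D (k = 0.140 min⁻¹)
    E → G (k = 0.0330 min⁻¹)
    Q + X → E (k = 3.10 M⁻¹ min⁻¹)
    E → L (k = 0.0340 min⁻¹)

The stay of 4.18 min read from the ochre readings is shorter than the time of the top, and at that top the supply of E in the flask, 4.14 × 10⁻⁴ M min⁻¹, is balanced by the loss of E. At 0.225 h the flask uses E 4.1 times as fast towards D as towards L, and at 2.00 h it holds 65.2% of D against 15.8% of L. The neighbour charged with 0.033 M of X has the same steps from E and the same Q charge, and with one stay for both flasks its top of 22.7%, higher than that of the flask, means a supply at the top 1.47 times as large, and it ends with 16.4% of L.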